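**Retrosynthetic overview**

1. The route rests on the C3–C4 bond of ring C. It joins the benzylic stereocentre C3 (carrying ring B) to the aroyl carbon C4 on ring A, so with the O1–C2 ether already in place it can be formed last by reductive union of an aroyl chloride with a racemic benzylic chloride.
2. Target ⇐ ketal hydrolysis and desilylation ⇐ (R)-isoflavanone with 7-O-TIPS and 2',3'-O-diphenylmethylene ⇐ C3–C4 closure (NiCl2(dme), chiral bis(oxazoline), Mn) ⇐ racemic chloro acid chloride ⇐ hydroxy acid.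
3. O1–C2 comes from etherification of a ring A salicylate (from 2,4-dihydroxybenzoic acid) with a ring B α-bromoketone (from 2',3'-dihydroxy-4'-methoxyacetophenone by ketalisation, C5' bromination, Stille prenylation and α-bromination), followed by ketone reduction.
4. Rings A and B are bought as arenes; ring C is the only ring formed, in step 11, which also sets C3.

Key step: step 11

Assumption: the sense of induction of the ring-closing coupling cannot be derived from the intermolecular case, so the route is written with whichever of the two equally available ligand enantiomers delivers the (R)-ketone, as fixed by the first run.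

**Route**

Step 1
Reactants: 1 2',3'-dihydroxy-4'-methoxyacetophenone
Product: 2 diphenylmethylene ketal 1-(7-methoxy-2,2-diphenyl-1,3-benzodioxol-4-yl)ethan-1-one
Conditions: Ph2CCl2 (1.5 equiv), Ph2O, 170 °C, N2 sweep
Reagents that add atoms: dichlorodiphenylmethane, ClC(Cl)(c1ccccc1)c1ccccc1
Why: Catechol ketalisation with a gem-dichloride, in which thermal double substitution by the two adjacent phenols with loss of HCl should give the 2,2-diphenyl-1,3-benzodioxole as a base-stable, non-migrating mask for both hydroxyls.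

Step 2
Reactants: 2 diphenylmethylene ketal 1-(7-methoxy-2,2-diphenyl-1,3-benzodioxol-4-yl)ethan-1-one
Product: 3 aryl bromide 1-(6-bromo-7-methoxy-2,2-diphenyl-1,3-benzodioxol-4-yl)ethan-1-one
Conditions: NBS, MeCN, 0 °C to rt
Reagents that add atoms: N-bromosuccinimide, O=C1CCC(=O)N1Br
Why: Electrophilic aromatic bromination should go to C6 of the benzodioxole (the future C5'), which is ortho to OMe, para to a ketal oxygen and meta to the acetyl group.

Step 3
Reactants: 3 aryl bromide 1-(6-bromo-7-methoxy-2,2-diphenyl-1,3-benzodioxol-4-yl)ethan-1-one; 4 tributyl(3-methylbut-2-en-1-yl)stannane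
Product: 5 prenyl arene 1-[7-methoxy-6-(3-methylbut-2-en-1-yl)-2,2-diphenyl-1,3-benzodioxol-4-yl]ethan-1-one
Conditions: Pd(PPh3)4 (5 mol %), DMF, 95 °C
Reagents that add atoms: tributyl(3-methylbut-2-en-1-yl)stannane, CCCC[Sn](CCCC)(CCCC)CC=C(C)C
Why: Stille cross-coupling of the aryl bromide with the prenylstannane, for which Pd(PPh3)4 in DMF is expected to transfer the allyl unit through its α-carbon and give the linear 3-methylbut-2-enyl arene.

Step 4
Reactants: 5 prenyl arene 1-[7-methoxy-6-(3-methylbut-2-en-1-yl)-2,2-diphenyl-1,3-benzodioxol-4-yl]ethan-1-one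
Product: 7 bromoketone 2-bromo-1-[7-methoxy-6-(3-methylbut-2-en-1-yl)-2,2-diphenyl-1,3-benzodioxol-4-yl]ethan-1-one, via trimethylsilyl enol ether 6 (not isolated)
Conditions: LiN(SiMe3)2, Me3SiCl, THF, −78 °C; then NBS, −78 to 0 °C
Reagents that add atoms: N-bromosuccinimide, O=C1CCC(=O)N1Br; chlorotrimethylsilane, C[Si](C)(C)Cl (its silyl group is carried in 6 only)
Why: Kinetic enolisation with O-silylation followed by bromination of the silyl enol ether, whose electron-rich C=C should react with NBS at −78 °C far faster than the prenyl olefin or the arene.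

Step 5
Reactants: 8 2,4-dihydroxybenzoic acid
Product: 9 allyl 2,4-dihydroxybenzoate
Conditions: allyl bromide, KHCO3, DMF, 40 °C
Reagents that add atoms: allyl bromide, C=CCBr
Why: Chemoselective carboxylate O-alkylation, since KHCO3 deprotonates only the acid and leaves both phenols free.

Step 6
Reactants: 9 allyl 2,4-dihydroxybenzoate
Product: 10 allyl 2-hydroxy-4-(triisopropylsilyloxy)benzoate
Conditions: TIPSCl, imidazole, DMF, 0 °C to rt
Reagents that add atoms: chlorotriisopropylsilane, CC(C)[Si](Cl)(C(C)C)C(C)C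
Why: Selective phenol silylation, because the 2-hydroxyl is hydrogen-bonded to the ester carbonyl and hindered, so only the 4-hydroxyl should be silylated.

Step 7
Reactants: 7 bromoketone 2-bromo-1-[7-methoxy-6-(3-methylbut-2-en-1-yl)-2,2-diphenyl-1,3-benzodioxol-4-yl]ethan-1-one; 10 allyl 2-hydroxy-4-(triisopropylsilyloxy)benzoate
Product: 11 keto ester allyl 2-{2-[7-methoxy-6-(3-methylbut-2-en-1-yl)-2,2-diphenyl-1,3-benzodioxol-4-yl]-2-oxoethoxy}-4-(triisopropylsilyloxy)benzoate
Conditions: K2CO3, acetone, rt to 40 °C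
Reagents that add atoms: none
Why: Williamson etherification of the salicylate phenol with the reactive phenacyl bromide should form the O1–C2 ether under mild carbonate conditions, the low temperature avoiding Dieckmann-type closure to a benzofuranone and loss of the silyl ether.

Step 8
Reactants: 11 keto ester allyl 2-{2-[7-methoxy-6-(3-methylbut-2-en-1-yl)-2,2-diphenyl-1,3-benzodioxol-4-yl]-2-oxoethoxy}-4-(triisopropylsilyloxy)benzoate
Product: 12 racemic hydroxy ester allyl 2-{2-hydroxy-2-[7-methoxy-6-(3-methylbut-2-en-1-yl)-2,2-diphenyl-1,3-benzodioxol-4-yl]ethoxy}-4-(triisopropylsilyloxy)benzoate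
Conditions: NaBH4, CeCl3·7H2O, MeOH–THF, −20 °C
Reagents that add atoms: none
Why: Luche reduction of the aryl ketone should give the benzylic alcohol without touching the ester or silyl ether, and the carbinol centre is left racemic because step 11 is stereoconvergent.

Step 9
Reactants: 12 racemic hydroxy ester allyl 2-{2-hydroxy-2-[7-methoxy-6-(3-methylbut-2-en-1-yl)-2,2-diphenyl-1,3-benzodioxol-4-yl]ethoxy}-4-(triisopropylsilyloxy)benzoate
Product: 13 racemic hydroxy acid 2-{2-hydroxy-2-[7-methoxy-6-(3-methylbut-2-en-1-yl)-2,2-diphenyl-1,3-benzodioxol-4-yl]ethoxy}-4-(triisopropylsilyloxy)benzoic acid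
Conditions: Pd(PPh3)4 (3 mol %), morpholine, THF, rt; pH 4 citrate work-up
Reagents that add atoms: none
Why: Tsuji–Trost deallylation, in which zerovalent palladium ionises the allyl ester and morpholine traps the allyl fragment, should free the acid while the aryl prenyl group, silyl ether and ketal stay inert.

Step 10
Reactants: 13 racemic hydroxy acid 2-{2-hydroxy-2-[7-methoxy-6-(3-methylbut-2-en-1-yl)-2,2-diphenyl-1,3-benzodioxol-4-yl]ethoxy}-4-(triisopropylsilyloxy)benzoic acid
Product: 14 racemic chloro acid chloride 2-{2-chloro-2-[7-methoxy-6-(3-methylbut-2-en-1-yl)-2,2-diphenyl-1,3-benzodioxol-4-yl]ethoxy}-4-(triisopropylsilyloxy)benzoyl chloride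
Conditions: 1-chloro-N,N,2-trimethylprop-1-en-1-amine (3 equiv), CH2Cl2, 0 °C to rt, 13 added to the reagent; volatiles removed in vacuo, used crude
Reagents that add atoms: 1-chloro-N,N,2-trimethylprop-1-en-1-amine, CC(C)=C(Cl)N(C)C
Why: Neutral chlorination with the α-chloroenamine converts the carboxylic acid into the acid chloride and the benzylic alcohol into the chloride without releasing HCl, so the prenyl olefin, ketal and silyl ether should survive, and inverse addition into excess reagent caps the hydroxyl before it can lactonise onto the activated acid.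

Step 11
Reactants: 14 racemic chloro acid chloride 2-{2-chloro-2-[7-methoxy-6-(3-methylbut-2-en-1-yl)-2,2-diphenyl-1,3-benzodioxol-4-yl]ethoxy}-4-(triisopropylsilyloxy)benzoyl chloride
Product: 15 protected isoflavanone (3R)-3-[7-methoxy-6-(3-methylbut-2-en-1-yl)-2,2-diphenyl-1,3-benzodioxol-4-yl]-7-(triisopropylsilyloxy)chroman-4-one
Conditions: NiCl2(dme) (15 mol %), Ph-BOX [2,2'-(propane-2,2-diyl)bis(4-phenyl-4,5-dihydrooxazole)] (18 mol %) of the enantiomeric series that gives the 3R configuration, Mn powder (3 equiv), 3 Å MS, DMA–THF (3:7), 20 °C, 14 added by syringe pump to a final 0.01 M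
Reagents that add atoms: none
Why: Proposed new method: zerovalent nickel bound to the bis(oxazoline) should insert into the aroyl C–Cl bond, a univalent nickel species should abstract chlorine from the benzylic chloride so that both enantiomers of 14 give the same planar C3 radical, and capture of this radical by the tethered acylnickel followed by C3–C4 reductive elimination should release the ketone while Mn returns nickel to its low-valent state. The closest known reaction type is the intermolecular NiCl2(dme)/bis(oxazoline)/Mn enantioconvergent reductive coupling of acid chlorides with racemic secondary benzylic chlorides; the ring-forming use with an aroyl chloride and a β-aryloxy benzylic chloride is without precedent. Ring C closes as a six-membered ring by C(acyl)–C(sp3) reductive elimination, which contracts the seven-membered nickelacycle Ni–C4–C4a–C8a–O1–C2–C3. The C3 configuration is controlled by the chiral ligand on nickel, which selects the face of the prochiral radical at capture, and it should persist because the medium contains no base. The step needs acyl–benzyl pairing within one molecule in preference to dimerisation and to loss of the ring A aryloxide from C2; the pre-formed O1–C2 tether, slow addition to high dilution and the short lifetime of any benzylic nickel species before reductive elimination are what secure it.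

Step 12
Reactants: 15 protected isoflavanone (3R)-3-[7-methoxy-6-(3-methylbut-2-en-1-yl)-2,2-diphenyl-1,3-benzodioxol-4-yl]-7-(triisopropylsilyloxy)chroman-4-one
Product: 16 catechol (3R)-3-[2,3-dihydroxy-4-methoxy-5-(3-methylbut-2-en-1-yl)phenyl]-7-(triisopropylsilyloxy)chroman-4-one
Conditions: TFA–H2O–CH2Cl2 (4:1:10), 0 °C; quench into cold pH 7 phosphate buffer
Reagents that add atoms: none
Why: Acid-catalysed ketal hydrolysis through the diphenyl(aryloxy)carbenium ion, run cold and briefly so that neither acid-catalysed enolisation at C3 nor Markovnikov addition to the prenyl olefin should compete.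

Step 13
Reactants: 16 catechol (3R)-3-[2,3-dihydroxy-4-methoxy-5-(3-methylbut-2-en-1-yl)phenyl]-7-(triisopropylsilyloxy)chroman-4-one
Product: 17 target (3R)-3-[2,3-dihydroxy-4-methoxy-5-(3-methylbut-2-en-1-yl)phenyl]-7-hydroxychroman-4-one
Conditions: HF·pyridine, pyridine, THF, 0 °C to rt
Reagents that add atoms: none
Why: Fluoride-mediated cleavage of the aryl silyl ether in a weakly acidic, non-basic medium, in which the α-aryl ketone should not enolise, so C3 stays (R).

**Compound list**

1 | 2',3'-dihydroxy-4'-methoxyacetophenone | CC(=O)c1ccc(OC)c(O)c1O | starting material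
2 | 1-(7-methoxy-2,2-diphenyl-1,3-benzodioxol-4-yl)ethan-1-one | CC(=O)c1ccc(OC)c2OC(c3ccccc3)(c3ccccc3)Oc12 | intermediate
3 | 1-(6-bromo-7-methoxy-2,2-diphenyl-1,3-benzodioxol-4-yl)ethan-1-one | CC(=O)c1cc(Br)c(OC)c2OC(c3ccccc3)(c3ccccc3)Oc12 | intermediate
4 | tributyl(3-methylbut-2-en-1-yl)stannane | CCCC[Sn](CCCC)(CCCC)CC=C(C)C | starting material
5 | 1-[7-methoxy-6-(3-methylbut-2-en-1-yl)-2,2-diphenyl-1,3-benzodioxol-4-yl]ethan-1-one | CC(=O)c1cc(CC=C(C)C)c(OC)c2OC(c3ccccc3)(c3ccccc3)Oc12 | intermediate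
6 | trimethylsilyl enol ether of 5 (not isolated) | C=C(O[Si](C)(C)C)c1cc(CC=C(C)C)c(OC)c2OC(c3ccccc3)(c3ccccc3)Oc12 | intermediate
7 | 2-bromo-1-[7-methoxy-6-(3-methylbut-2-en-1-yl)-2,2-diphenyl-1,3-benzodioxol-4-yl]ethan-1-one | O=C(CBr)c1cc(CC=C(C)C)c(OC)c2OC(c3ccccc3)(c3ccccc3)Oc12 | intermediate
8 | 2,4-dihydroxybenzoic acid | O=C(O)c1ccc(O)cc1O | starting material
9 | allyl 2,4-dihydroxybenzoate | C=CCOC(=O)c1ccc(O)cc1O | intermediate
10 | allyl 2-hydroxy-4-(triisopropylsilyloxy)benzoate | C=CCOC(=O)c1ccc(O[Si](C(C)C)(C(C)C)C(C)C)cc1O | intermediate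
11 | allyl 2-{2-[7-methoxy-6-(3-methylbut-2-en-1-yl)-2,2-diphenyl-1,3-benzodioxol-4-yl]-2-oxoethoxy}-4-(triisopropylsilyloxy)benzoate | C=CCOC(=O)c1ccc(O[Si](C(C)C)(C(C)C)C(C)C)cc1OCC(=O)c1cc(CC=C(C)C)c(OC)c2OC(c3ccccc3)(c3ccccc3)Oc12 | intermediate
12 | racemic allyl 2-{2-hydroxy-2-[7-methoxy-6-(3-methylbut-2-en-1-yl)-2,2-diphenyl-1,3-benzodioxol-4-yl]ethoxy}-4-(triisopropylsilyloxy)benzoate | C=CCOC(=O)c1ccc(O[Si](C(C)C)(C(C)C)C(C)C)cc1OCC(O)c1cc(CC=C(C)C)c(OC)c2OC(c3ccccc3)(c3ccccc3)Oc12 | intermediate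
13 | racemic 2-{2-hydroxy-2-[7-methoxy-6-(3-methylbut-2-en-1-yl)-2,2-diphenyl-1,3-benzodioxol-4-yl]ethoxy}-4-(triisopropylsilyloxy)benzoic acid | OC(=O)c1ccc(O[Si](C(C)C)(C(C)C)C(C)C)cc1OCC(O)c1cc(CC=C(C)C)c(OC)c2OC(c3ccccc3)(c3ccccc3)Oc12 | intermediate
14 | racemic 2-{2-chloro-2-[7-methoxy-6-(3-methylbut-2-en-1-yl)-2,2-diphenyl-1,3-benzodioxol-4-yl]ethoxy}-4-(triisopropylsilyloxy)benzoyl chloride | COc1c(CC=C(C)C)cc(C(Cl)COc2cc(O[Si](C(C)C)(C(C)C)C(C)C)ccc2C(Cl)=O)c2OC(c3ccccc3)(c3ccccc3)Oc12 | intermediate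
15 | (3R)-3-[7-methoxy-6-(3-methylbut-2-en-1-yl)-2,2-diphenyl-1,3-benzodioxol-4-yl]-7-(triisopropylsilyloxy)chroman-4-one | COc1c(CC=C(C)C)cc([C@@H]2COc3cc(O[Si](C(C)C)(C(C)C)C(C)C)ccc3C2=O)c2OC(c3ccccc3)(c3ccccc3)Oc12 | intermediate
16 | (3R)-3-[2,3-dihydroxy-4-methoxy-5-(3-methylbut-2-en-1-yl)phenyl]-7-(triisopropylsilyloxy)chroman-4-one | COc1c(CC=C(C)C)cc([C@@H]2COc3cc(O[Si](C(C)C)(C(C)C)C(C)C)ccc3C2=O)c(O)c1O | intermediate
17 | (3R)-3-[2,3-dihydroxy-4-methoxy-5-(3-methylbut-2-en-1-yl)phenyl]-7-hydroxychroman-4-one | COc1c(CC=C(C)C)cc([C@@H]2COc3cc(O)ccc3C2=O)c(O)c1O | target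

**Step count**

Total steps: 13. Longest linear sequence: 11 steps (steps 1–4 and 7–13, from 1).

**Steps most likely to fail**

Step 11. The closure may fail through loss of the ring A aryloxide from a benzylic nickel species, through intermolecular coupling in place of ring closure, or through weak facial discrimination at radical capture. The fallback uses only known reaction types, sets out from 3 and comes back at 15:
- Baeyer–Villiger oxidation of 3 (mCPBA, NaHCO3, CH2Cl2) should give 6-bromo-7-methoxy-2,2-diphenyl-1,3-benzodioxol-4-yl acetate F1.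
- Methanolysis (K2CO3, MeOH) should give 6-bromo-7-methoxy-2,2-diphenyl-1,3-benzodioxol-4-ol F2.
- Stille coupling with 4 (Pd(PPh3)4, DMF) should give 7-methoxy-6-(3-methylbut-2-en-1-yl)-2,2-diphenyl-1,3-benzodioxol-4-ol F3.
- Tf2O and pyridine should convert it into the aryl triflate F4.
- Commercial 7-hydroxychroman-4-one is silylated (TIPSCl, imidazole) to 7-(triisopropylsilyloxy)chroman-4-one F5.
- Palladium-catalysed ketone α-arylation of F5 with F4 (Pd2(dba)3, XPhos, K3PO4, toluene, 80 °C) should give the racemic protected isoflavanone F6.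
- Asymmetric transfer hydrogenation with dynamic kinetic resolution (RuCl(p-cymene)[(R,R)-TsDPEN] or its antipode, HCO2H–Et3N, EtOAc, 40 °C), in which the amine racemises C3 while one enantiomer is reduced, should give the cis-(3R,4R)-isoflavan-4-ol F7.
- Buffered Dess–Martin oxidation (NaHCO3, CH2Cl2, 0 °C) should return the ketone 15 without touching C3.

Step 10. The hydroxyl may lactonise onto the activated acid to a seven-membered lactone before it is chlorinated, and the electron-rich benzylic chloride may ionise or hydrolyse on handling. The fallback changes the order of events so that no hydroxyl is present when the acid is activated; it sets out from 12 and comes back at 14: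
- Treatment of 12 with the α-chloroenamine (1.2 equiv, CH2Cl2, 0 °C) should give the chloro allyl ester F8.
- Deallylation with Pd(PPh3)4 and PhSiH3 as a neutral, non-nucleophilic allyl acceptor should give the chloro acid F9.
- A second portion of the α-chloroenamine (1.1 equiv) should convert F9 into 14.

Step 12. Acid-promoted enolisation may erode the configuration at C3, and trifluoroacetic acid or water may add across the prenyl olefin. The fallback separates ketal removal from stereocontrol, so that the last step is a non-enolising fluoride deprotection; it sets out from 15 and comes back at 17: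
- The ketal is hydrolysed under conditions chosen only for chemoselectivity (AcOH–H2O 4:1, 60 °C), accepting loss of configuration, to give the racemic catechol F10.
- Silylation (TBSCl, imidazole, DMF) should give the racemic tris-silyl ketone F11.
- Asymmetric transfer hydrogenation with dynamic kinetic resolution (same ruthenium catalyst as above) should give the cis-(3R,4R)-alcohol F12.
- Buffered Dess–Martin oxidation should give the (R)-tris-silyl ketone F13.
- HF·pyridine should remove all three silyl groups to give 17.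

**Further compounds**

F1 | step 11 | 6-bromo-7-methoxy-2,2-diphenyl-1,3-benzodioxol-4-yl acetate | CC(=O)Oc1cc(Br)c(OC)c2OC(c3ccccc3)(c3ccccc3)Oc12
F2 | step 11 | 6-bromo-7-methoxy-2,2-diphenyl-1,3-benzodioxol-4-ol | Oc1cc(Br)c(OC)c2OC(c3ccccc3)(c3ccccc3)Oc12
F3 | step 11 | 7-methoxy-6-(3-methylbut-2-en-1-yl)-2,2-diphenyl-1,3-benzodioxol-4-ol | Oc1cc(CC=C(C)C)c(OC)c2OC(c3ccccc3)(c3ccccc3)Oc12
F4 | step 11 | 7-methoxy-6-(3-methylbut-2-en-1-yl)-2,2-diphenyl-1,3-benzodioxol-4-yl trifluoromethanesulfonate | O=S(=O)(Oc1cc(CC=C(C)C)c(OC)c2OC(c3ccccc3)(c3ccccc3)Oc12)C(F)(F)F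
F5 | step 11 | 7-(triisopropylsilyloxy)chroman-4-one | O=C1CCOc2cc(O[Si](C(C)C)(C(C)C)C(C)C)ccc12
F6 | step 11 | racemic 3-[7-methoxy-6-(3-methylbut-2-en-1-yl)-2,2-diphenyl-1,3-benzodioxol-4-yl]-7-(triisopropylsilyloxy)chroman-4-one | COc1c(CC=C(C)C)cc(C2COc3cc(O[Si](C(C)C)(C(C)C)C(C)C)ccc3C2=O)c2OC(c3ccccc3)(c3ccccc3)Oc12
F7 | step 11 | (3R,4R)-3-[7-methoxy-6-(3-methylbut-2-en-1-yl)-2,2-diphenyl-1,3-benzodioxol-4-yl]-7-(triisopropylsilyloxy)chroman-4-ol | COc1c(CC=C(C)C)cc([C@@H]2COc3cc(O[Si](C(C)C)(C(C)C)C(C)C)ccc3[C@@H]2O)c2OC(c3ccccc3)(c3ccccc3)Oc12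
F8 | step 10 | racemic allyl 2-{2-chloro-2-[7-methoxy-6-(3-methylbut-2-en-1-yl)-2,2-diphenyl-1,3-benzodioxol-4-yl]ethoxy}-4-(triisopropylsilyloxy)benzoate | C=CCOC(=O)c1ccc(O[Si](C(C)C)(C(C)C)C(C)C)cc1OCC(Cl)c1cc(CC=C(C)C)c(OC)c2OC(c3ccccc3)(c3ccccc3)Oc12
F9 | step 10 | racemic 2-{2-chloro-2-[7-methoxy-6-(3-methylbut-2-en-1-yl)-2,2-diphenyl-1,3-benzodioxol-4-yl]ethoxy}-4-(triisopropylsilyloxy)benzoic acid | OC(=O)c1ccc(O[Si](C(C)C)(C(C)C)C(C)C)cc1OCC(Cl)c1cc(CC=C(C)C)c(OC)c2OC(c3ccccc3)(c3ccccc3)Oc12
F10 | step 12 | racemic 3-[2,3-dihydroxy-4-methoxy-5-(3-methylbut-2-en-1-yl)phenyl]-7-(triisopropylsilyloxy)chroman-4-one | COc1c(CC=C(C)C)cc(C2COc3cc(O[Si](C(C)C)(C(C)C)C(C)C)ccc3C2=O)c(O)c1O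
F11 | step 12 | racemic 3-[2,3-bis(tert-butyldimethylsilyloxy)-4-methoxy-5-(3-methylbut-2-en-1-yl)phenyl]-7-(triisopropylsilyloxy)chroman-4-one | COc1c(CC=C(C)C)cc(C2COc3cc(O[Si](C(C)C)(C(C)C)C(C)C)ccc3C2=O)c(O[Si](C)(C)C(C)(C)C)c1O[Si](C)(C)C(C)(C)C
F12 | step 12 | (3R,4R)-3-[2,3-bis(tert-butyldimethylsilyloxy)-4-methoxy-5-(3-methylbut-2-en-1-yl)phenyl]-7-(triisopropylsilyloxy)chroman-4-ol | COc1c(CC=C(C)C)cc([C@@H]2COc3cc(O[Si](C(C)C)(C(C)C)C(C)C)ccc3[C@@H]2O)c(O[Si](C)(C)C(C)(C)C)c1O[Si](C)(C)C(C)(C)C
F13 | step 12 | (3R)-3-[2,3-bis(tert-butyldimethylsilyloxy)-4-methoxy-5-(3-methylbut-2-en-1-yl)phenyl]-7-(triisopropylsilyloxy)chroman-4-one | COc1c(CC=C(C)C)cc([C@@H]2COc3cc(O[Si](C(C)C)(C(C)C)C(C)C)ccc3C2=O)c(O[Si](C)(C)C(C)(C)C)c1O[Si](C)(C)C(C)(C)C
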